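**Plan**

- Retrosynthetic cuts, in order: C11–OAc; C11–O and C12–H back to a C11=C12 alkene; the oxepane bond O–C16; C15=C16 back to an acetyl group on C14; then C1–C10 together with C13–C14 in one [4+2] event; then C1=C14 and C10=C11 (Wittig), C6–O/C7–H, C6=C7 (metathesis), C3–C4, C3–CH3, C2–C1, the ether O–CH2 bond and C7–C8.
- Enabling feature: the cyclohexane C1/C10/C11/C12/C13/C14 is a Diels–Alder retron fused to the tetrahydrofuran O/C2/C1/C10/C9. The ether oxygen between C2 and C9 inside the nine-membered oxonane is a three-atom tether that holds diene terminus C10 and enone carbon C1 on one ring face.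
- Forward ring order: oxonene (ring-closing metathesis) → saturated oxonane carrying C6–OMe and C7–CH3 → cyclohexene plus tetrahydrofuran in the cycloaddition → oxepane (C3–O–C16) → C11/C12 adjustment.
- Stereochemistry: C9 from (S)-benzyl glycidyl ether; C2 by oxazolidinone-controlled alkylation; C3 by chelation-controlled Grignard addition; C6 and C7 by cis delivery across the ring from the C3 oxygen; C1, C10 and C14 in the cycloaddition; C15, C12 and C11 by substrate-controlled hydroborations and a ketone reduction.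

Key step: step 15

Remark: locants C1–C16 are those of the target skeleton (C2 and C9 flank the bridging ether oxygen; C3 bears CH3 and the oxepane oxygen; C6 bears OMe; C7, C12 and C15 bear CH3; C11 bears OAc; C16 is the OCH2 carbon). β denotes the face of H-1 and H-10. The tertiary C3 hydroxyl is assumed to be inert enough to be carried unprotected from step 7 until it is used as a nucleophile in step 18.

**Step 1**
Reactants: 1 (S)-benzyl glycidyl ether
Product: 2 (S)-1-(benzyloxy)-4-methylpent-4-en-2-ol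
Conditions: CH2=C(CH3)MgBr, CuI (10 mol%), THF, −40 → 0 °C
Reagents that add atoms: isopropenylmagnesium bromide C=C(C)[Mg]Br
Why: Copper-catalysed Grignard opening of the terminal epoxide at its CH2 carbon (SN2) installs C7/C8 and leaves the glycidyl stereocentre (future C9) untouched.

**Step 2**
Reactants: 2 (S)-1-(benzyloxy)-4-methylpent-4-en-2-ol
Product: 3 {[(S)-1-(benzyloxy)-4-methylpent-4-en-2-yl]oxy}acetic acid
Conditions: NaH, BrCH2CO2H, THF, 0 °C → rt
Reagents that add atoms: bromoacetic acid OC(=O)CBr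
Why: Williamson etherification of the secondary alkoxide with sodium bromoacetate forms the future C9–O–C2 ether without touching the stereocentre.

**Step 3**
Reactants: 3 {[(S)-1-(benzyloxy)-4-methylpent-4-en-2-yl]oxy}acetic acid
Product: 5 (R)-4-benzyl-3-({[(S)-1-(benzyloxy)-4-methylpent-4-en-2-yl]oxy}acetyl)oxazolidin-2-one, via mixed pivalic anhydride 4 (not isolated)
Conditions: t-BuCOCl, Et3N, THF, −78 → 0 °C; then (R)-4-benzyl-2-oxazolidinone, n-BuLi, THF, −78 → 0 °C
Reagents that add atoms: (R)-4-benzyl-2-oxazolidinone O=C1N[C@H](Cc2ccccc2)CO1; pivaloyl chloride CC(C)(C)C(Cl)=O (kept only in 4)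
Why: N-acylation of the lithiated oxazolidinone by the mixed anhydride at its less hindered carbonyl gives the glycolyl imide needed for auxiliary-controlled alkylation.

**Step 4**
Reactants: 5 (R)-4-benzyl-3-({[(S)-1-(benzyloxy)-4-methylpent-4-en-2-yl]oxy}acetyl)oxazolidin-2-one
Product: 6 (R)-4-benzyl-3-[(S)-2-{[(S)-1-(benzyloxy)-4-methylpent-4-en-2-yl]oxy}-3-(triisopropylsilyloxy)propanoyl]oxazolidin-2-one
Conditions: NaN(SiMe3)2, THF, −78 °C; then i-Pr3SiOCH2Cl, tetrabutylammonium iodide (cat.), −78 → −45 °C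
Reagents that add atoms: (triisopropylsiloxy)methyl chloride ClCO[Si](C(C)C)(C(C)C)C(C)C
Why: Evans-type alkylation of the chelated Z sodium glycolate enolate with an alkoxymethyl chloride; the electrophile enters anti to the benzyl group of the (R)-auxiliary, which sets C2 and brings in C1 as a silyl-protected CH2OH.

**Step 5**
Reactants: 6 (R)-4-benzyl-3-[(S)-2-{[(S)-1-(benzyloxy)-4-methylpent-4-en-2-yl]oxy}-3-(triisopropylsilyloxy)propanoyl]oxazolidin-2-one
Product: 7 (S)-2-{[(S)-1-(benzyloxy)-4-methylpent-4-en-2-yl]oxy}-N-methoxy-N-methyl-3-(triisopropylsilyloxy)propanamide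
Conditions: MeNH(OMe)·HCl, AlMe3, CH2Cl2, −20 → 0 °C
Reagents that add atoms: N,O-dimethylhydroxylamine hydrochloride CNOC.Cl
Why: Aluminium amide transamination of the imide (Weinreb amide formation) removes the auxiliary without epimerising the α-alkoxy centre.

**Step 6**
Reactants: 7 (S)-2-{[(S)-1-(benzyloxy)-4-methylpent-4-en-2-yl]oxy}-N-methoxy-N-methyl-3-(triisopropylsilyloxy)propanamide
Product: 8 (S)-3-{[(S)-1-(benzyloxy)-4-methylpent-4-en-2-yl]oxy}-4-(triisopropylsilyloxy)butan-2-one
Conditions: MeMgBr, THF, −20 → 0 °C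
Reagents that add atoms: methylmagnesium bromide C[Mg]Br
Why: Weinreb ketone synthesis; the chelated tetrahedral intermediate stops at the methyl ketone and supplies the C3 methyl group.

**Step 7**
Reactants: 8 (S)-3-{[(S)-1-(benzyloxy)-4-methylpent-4-en-2-yl]oxy}-4-(triisopropylsilyloxy)butan-2-one
Product: 9 (2S,3S)-2-{[(S)-1-(benzyloxy)-4-methylpent-4-en-2-yl]oxy}-3-methyl-1-(triisopropylsilyloxy)hept-6-en-3-ol
Conditions: CH2=CHCH2CH2MgBr, MgBr2·OEt2, CH2Cl2/Et2O, −78 °C
Reagents that add atoms: but-3-enylmagnesium bromide C=CCC[Mg]Br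
Why: Cram-chelate-controlled Grignard addition; magnesium bridges the ketone and the C2 ether oxygen (the silyl ether does not chelate), and the butenyl group enters anti to CH2OSi, which sets C3.

**Step 8**
Reactants: 9 (2S,3S)-2-{[(S)-1-(benzyloxy)-4-methylpent-4-en-2-yl]oxy}-3-methyl-1-(triisopropylsilyloxy)hept-6-en-3-ol
Product: 10 (2S,3S,9S,6Z)-9-(benzyloxymethyl)-3,7-dimethyl-2-(triisopropylsilyloxymethyl)-2,3,4,5,8,9-hexahydrooxonin-3-ol
Conditions: second-generation Grubbs catalyst RuCl2(=CHPh)(H2IMes)(PCy3) (10 mol%), CH2Cl2 (0.002 M), 40 °C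
Reagents that add atoms: none
Why: Ring-closing metathesis of the monosubstituted and 1,1-disubstituted alkenes closes the nine-membered ether; gauche C–O bonds at C2/C3 and at the ether favour the folded chain, and ring size enforces the Z trisubstituted C6=C7 alkene.

**Step 9**
Reactants: 10 (2S,3S,9S,6Z)-9-(benzyloxymethyl)-3,7-dimethyl-2-(triisopropylsilyloxymethyl)-2,3,4,5,8,9-hexahydrooxonin-3-ol
Product: 13 (2S,3S,6R,7R,9S)-9-(benzyloxymethyl)-3,7-dimethyl-2-(triisopropylsilyloxymethyl)oxonane-3,6-diol, via C3 hydrodimethylsilyl ether 11 (not isolated), via bridged cyclic siloxane 12 (not isolated)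
Conditions: HSiMe2Cl, Et3N, DMAP (cat.), CH2Cl2, 0 °C; then Pt2[(CH2=CHSiMe2)2O]3 (zerovalent platinum, 1 mol%), toluene (0.005 M), 60 °C; then KF, KHCO3, 30% H2O2, THF/MeOH, rt
Reagents that add atoms: hydrogen peroxide OO; chlorodimethylsilane C[SiH](C)Cl (kept only in 11 and 12)
Why: Proposed new method: the only free hydroxyl is silylated to the Si–H ether 11, and platinum-catalysed hydrosilylation (Si–H oxidative addition, alkene insertion, C–Si reductive elimination, overall syn) then adds Si and H across C6=C7; because silicon is anchored to the C3 oxygen it can reach only the alkene face syn to the C3–O bond, bonding to the less substituted C6 (six-membered 1-oxa-2-silacyclohexane spanning C3 and C6) while H goes to C7 on the same face, and Tamao oxidation with retention gives the C6 alcohol cis to the C3 oxygen with H-7 on that face, i.e. the C6 and C7 configurations of the target independent of any conformational bias of the ring; closest known reaction type: Tamao–Ito intramolecular hydrosilylation of homoallylic and bishomoallylic hydrodimethylsilyl ethers followed by Tamao–Fleming oxidation, which has not been shown transannularly across a nine-membered ring.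

**Step 10**
Reactants: 13 (2S,3S,6R,7R,9S)-9-(benzyloxymethyl)-3,7-dimethyl-2-(triisopropylsilyloxymethyl)oxonane-3,6-diol
Product: 14 (2S,3S,6R,7R,9S)-9-(benzyloxymethyl)-6-methoxy-3,7-dimethyl-2-(triisopropylsilyloxymethyl)oxonan-3-ol
Conditions: Me3O+ BF4−, 1,8-bis(dimethylamino)naphthalene, CH2Cl2, 0 °C → rt
Reagents that add atoms: trimethyloxonium tetrafluoroborate C[O+](C)C.F[B-](F)(F)F
Why: O-Methylation under non-basic conditions (Meerwein salt with a hindered amine) should take the secondary C6 hydroxyl and leave the hindered tertiary C3 hydroxyl free.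

**Step 11**
Reactants: 14 (2S,3S,6R,7R,9S)-9-(benzyloxymethyl)-6-methoxy-3,7-dimethyl-2-(triisopropylsilyloxymethyl)oxonan-3-ol
Product: 15 (2S,3S,6R,7R,9S)-9-(hydroxymethyl)-6-methoxy-3,7-dimethyl-2-(triisopropylsilyloxymethyl)oxonan-3-ol
Conditions: H2 (1 atm), 10% Pd/C, EtOAc, rt
Reagents that add atoms: none
Why: Hydrogenolysis of the benzyl ether frees the C10 hydroxyl at the one stage where the molecule holds no alkene; the silyl ether is untouched.

**Step 12**
Reactants: 15 (2S,3S,6R,7R,9S)-9-(hydroxymethyl)-6-methoxy-3,7-dimethyl-2-(triisopropylsilyloxymethyl)oxonan-3-ol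
Product: 17 (E)-4-[(2S,3S,6R,7R,9S)-3-hydroxy-6-methoxy-3,7-dimethyl-2-(triisopropylsilyloxymethyl)oxonan-9-yl]but-3-en-2-one, via C10 aldehyde 16 (not isolated)
Conditions: (COCl)2, DMSO, CH2Cl2, −78 °C; Et3N; then Ph3P=CHC(O)CH3, −78 °C → rt
Reagents that add atoms: 1-(triphenylphosphoranylidene)propan-2-one CC(=O)C=P(c1ccccc1)(c1ccccc1)c1ccccc1
Why: One-pot Swern oxidation and Wittig olefination with a stabilised ylide give the E enone (C10=C11, C12 ketone); the oxidant is consumed before the aldehyde can equilibrate with its lactol onto the C3 hydroxyl, so over-oxidation to a lactone is avoided.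

**Step 13**
Reactants: 17 (E)-4-[(2S,3S,6R,7R,9S)-3-hydroxy-6-methoxy-3,7-dimethyl-2-(triisopropylsilyloxymethyl)oxonan-9-yl]but-3-en-2-one
Product: 18 (2S,3S,6R,7R,9S)-6-methoxy-3,7-dimethyl-9-[(E)-3-methylbuta-1,3-dienyl]-2-(triisopropylsilyloxymethyl)oxonan-3-ol
Conditions: Cp2Ti(μ-Cl)(μ-CH2)AlMe2, pyridine, THF, −40 → 0 °C
Reagents that add atoms: Tebbe reagent (titanocene methylidene with dimethylaluminium chloride) [CH2]=[Ti](C1C=CC=C1)C1C=CC=C1.C[Al](C)Cl
Why: Tebbe methylenation of the enone carbonyl gives the 2-methyl-1,3-diene (C10=C11–C12(CH3)=C13) under non-basic conditions, so the C3 alkoxide is not generated and cannot add to C10 of the enone.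

**Step 14**
Reactants: 18 (2S,3S,6R,7R,9S)-6-methoxy-3,7-dimethyl-9-[(E)-3-methylbuta-1,3-dienyl]-2-(triisopropylsilyloxymethyl)oxonan-3-ol
Product: 19 (2S,3S,6R,7R,9S)-2-(hydroxymethyl)-6-methoxy-3,7-dimethyl-9-[(E)-3-methylbuta-1,3-dienyl]oxonan-3-ol
Conditions: Bu4NF, THF, 0 °C → rt
Reagents that add atoms: none
Why: Fluoride cleavage of the primary triisopropylsilyl ether frees the C1 hydroxyl under conditions that leave the diene intact.

**Step 15**
Reactants: 19 (2S,3S,6R,7R,9S)-2-(hydroxymethyl)-6-methoxy-3,7-dimethyl-9-[(E)-3-methylbuta-1,3-dienyl]oxonan-3-ol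
Product: 22 tricyclic methyl ketone (cyclohexene C1/C10/C11=C12/C13/C14 cis-fused to the tetrahydrofuran O/C2/C1/C10/C9 on the oxonane; acetyl on C14; H-1 and H-10 cis and both trans to H-2 and H-9; H-14 trans to H-1), via C1 aldehyde 20 (not isolated), via enone tetraene 21 (not isolated)
Conditions: Dess–Martin periodinane, NaHCO3, CH2Cl2, 0 °C; then Ph3P=CHC(O)CH3, CH2Cl2, rt → 40 °C; then toluene, 60 °C
Reagents that add atoms: 1-(triphenylphosphoranylidene)propan-2-one CC(=O)C=P(c1ccccc1)(c1ccccc1)c1ccccc1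
Why: Buffered Dess–Martin oxidation gives aldehyde 20, which the stabilised ylide converts (Wittig, E-selective) into enone 21; in 21 the ether oxygen between C2 and C9 is a three-atom tether that holds diene terminus C10 and enone β-carbon C1 on one face of the nine-membered ring, so a concerted suprafacial [4+2] cycloaddition forms C1–C10 and C13–C14 (closest known reaction type: the intramolecular Diels–Alder reaction of cis-2,9-disubstituted oxonenes that carry a diene on C9 and an enone on C2). The cyclohexene (C1, C10, C11, C12, C13, C14) is closed by the cycloaddition itself and the tetrahydrofuran (O, C2, C1, C10, C9) is closed as the tether ring by the C1–C10 bond. The trans relation of H-1 and H-14 follows from the E geometry of the enone, and the cis ring fusion (H-1/H-10) from the tether-endo, acetyl-exo transition state that the short tether enforces. The facial sense at C1 and C10 (both H trans to H-2 and H-9) is controlled by allylic 1,3-strain: H-2 and H-9 lie in the planes of their alkenes, so the six-membered ring can grow only on the side of the ether bridge away from C3 and C8. Regiochemistry is fixed by the tether and is electronically matched (C10 is the nucleophilic diene terminus, C1 the electrophilic β-carbon), so the step needs only this facial and exo selectivity.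

**Step 16**
Reactants: 22 tricyclic methyl ketone
Product: 23 tricyclic isopropenyl compound (C14 bears C(CH3)=CH2; C15=C16)
Conditions: Ph3PCH3Br, KOt-Bu, THF, 0 °C → rt
Reagents that add atoms: methyltriphenylphosphonium bromide C[P+](c1ccccc1)(c1ccccc1)c1ccccc1.[Br-]
Why: Wittig methylenation turns the acetyl group into the isopropenyl group (C16 added); the equatorial, trans C14 centre is the thermodynamically preferred one and should survive the basic ylide.

**Step 17**
Reactants: 23 tricyclic isopropenyl compound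
Product: 25 tricyclic primary alcohol (C15 stereocentre bearing CH3; C16–OH), via B-alkyl-9-BBN adduct 24 (not isolated)
Conditions: 9-BBN, THF, 0 °C → rt; then NaOH, H2O2, 0 °C
Reagents that add atoms: hydrogen peroxide OO; 9-borabicyclo[3.3.1]nonane B1C2CCCC1CCC2 (kept only in 24)
Why: Hydroboration–oxidation; 9-BBN takes the 1,1-disubstituted alkene and leaves the trisubstituted C11=C12 alkene, and with H-14 in the alkene plane (allylic strain) boron adds to the face flanked by the C13 methylene, away from C1 and its C2 substituent, which sets C15.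

**Step 18**
Reactants: 25 tricyclic primary alcohol
Product: 27 tetracyclic alkene (oxepane C3–O–C16 closed; C11=C12 still present), via primary triflate 26 (not isolated)
Conditions: Tf2O, 2,6-lutidine, CH2Cl2, −78 → 0 °C
Reagents that add atoms: triflic anhydride O=S(=O)(OS(=O)(=O)C(F)(F)F)C(F)(F)F (kept only in 26)
Why: Selective triflation of the primary hydroxyl and intramolecular SN2 displacement by the tertiary C3 hydroxyl (7-exo-tet etherification) closes the trans-fused oxepane; C2 and C15 are gauche on the diequatorial C1–C14 bond, which brings C3–OH and C16 together.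

**Step 19**
Reactants: 27 tetracyclic alkene
Product: 29 tetracyclic 11β-alcohol (12α-CH3), via C11 alkylborane 28 (not isolated)
Conditions: BH3·THF, THF, 0 °C → rt; then NaOH, H2O2, 0 °C
Reagents that add atoms: hydrogen peroxide OO; borane–tetrahydrofuran B.C1CCOC1 (boron kept only in 28)
Why: Hydroboration–oxidation; borane adds syn and anti-Markovnikov to C11=C12 from the β face, opposite the pseudoaxial C9 substituent at C10, which sets the α-methyl at C12; the 11β-hydroxyl formed with it is corrected in steps 20 and 21.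

**Step 20**
Reactants: 29 tetracyclic 11β-alcohol
Product: 30 tetracyclic C11 ketone
Conditions: Dess–Martin periodinane, NaHCO3, CH2Cl2, 0 °C
Reagents that add atoms: none
Why: Buffered Dess–Martin oxidation gives the ketone under neutral conditions, which protects the epimerisable C12 and C10 centres and the β-alkoxy C9–O bond.

**Step 21**
Reactants: 30 tetracyclic C11 ketone
Product: 31 tetracyclic 11α-alcohol (deacetyl target)
Conditions: NaBH4, CeCl3·7H2O, MeOH, −40 °C
Reagents that add atoms: none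
Why: Hydride reduction by axial attack from the β face (the equatorial path is blocked by the axial C9 and C12-methyl groups) gives the equatorial α-alcohol, which sets C11; the cerium salt keeps the medium non-basic.

**Step 22**
Reactants: 31 tetracyclic 11α-alcohol
Product: 32 target, (1S,2S,3S,6R,7R,9S,10R,11R,12R,14S,15R)-11-acetoxy-6-methoxy tetracycle
Conditions: Ac2O, Et3N, DMAP (cat.), CH2Cl2, rt
Reagents that add atoms: acetic anhydride CC(=O)OC(C)=O
Why: DMAP-catalysed acetylation of the only free hydroxyl completes the target without touching any stereocentre.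

**Compound list**

1 | (S)-benzyl glycidyl ether | C1O[C@@H]1COCc2ccccc2 | starting material
2 | (S)-1-(benzyloxy)-4-methylpent-4-en-2-ol | C=C(C)C[C@@H](COCc1ccccc1)O | intermediate
3 | {[(S)-1-(benzyloxy)-4-methylpent-4-en-2-yl]oxy}acetic acid | C=C(C)C[C@@H](COCc1ccccc1)OCC(=O)O | intermediate
4 | mixed pivalic anhydride of 3 | C=C(C)C[C@@H](COCc1ccccc1)OCC(=O)OC(=O)C(C)(C)C | intermediate (not isolated)
5 | (R)-4-benzyl-3-({[(S)-1-(benzyloxy)-4-methylpent-4-en-2-yl]oxy}acetyl)oxazolidin-2-one | C=C(C)C[C@@H](COCc1ccccc1)OCC(=O)N1[C@H](Cc2ccccc2)COC1=O | intermediate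
6 | (R)-4-benzyl-3-[(S)-2-{[(S)-1-(benzyloxy)-4-methylpent-4-en-2-yl]oxy}-3-(triisopropylsilyloxy)propanoyl]oxazolidin-2-one | C=C(C)C[C@@H](COCc1ccccc1)O[C@@H](CO[Si](C(C)C)(C(C)C)C(C)C)C(=O)N1[C@H](Cc2ccccc2)COC1=O | intermediate
7 | (S)-2-{[(S)-1-(benzyloxy)-4-methylpent-4-en-2-yl]oxy}-N-methoxy-N-methyl-3-(triisopropylsilyloxy)propanamide | C=C(C)C[C@@H](COCc1ccccc1)O[C@@H](CO[Si](C(C)C)(C(C)C)C(C)C)C(=O)N(C)OC | intermediate
8 | (S)-3-{[(S)-1-(benzyloxy)-4-methylpent-4-en-2-yl]oxy}-4-(triisopropylsilyloxy)butan-2-one | C=C(C)C[C@@H](COCc1ccccc1)O[C@@H](CO[Si](C(C)C)(C(C)C)C(C)C)C(C)=O | intermediate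
9 | (2S,3S)-2-{[(S)-1-(benzyloxy)-4-methylpent-4-en-2-yl]oxy}-3-methyl-1-(triisopropylsilyloxy)hept-6-en-3-ol | C=C(C)C[C@@H](COCc1ccccc1)O[C@@H](CO[Si](C(C)C)(C(C)C)C(C)C)[C@@](C)(O)CCC=C | intermediate
10 | (2S,3S,9S,6Z)-9-(benzyloxymethyl)-3,7-dimethyl-2-(triisopropylsilyloxymethyl)-2,3,4,5,8,9-hexahydrooxonin-3-ol | O1[C@@H](CO[Si](C(C)C)(C(C)C)C(C)C)[C@@](C)(O)CC/C=C(C)\C[C@H]1COCc2ccccc2 | intermediate
11 | C3 O-(dimethylsilyl) ether of 10 | O1[C@@H](CO[Si](C(C)C)(C(C)C)C(C)C)[C@@](C)(O[SiH](C)C)CC/C=C(C)\C[C@H]1COCc2ccccc2 | intermediate (not isolated)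
12 | bridged cyclic siloxane (SiMe2 bonded to C6 and to the C3 oxygen; H-7 cis to Si) | O1[C@@H](CO[Si](C(C)C)(C(C)C)C(C)C)[C@]2(C)CC[C@@H]([Si](C)(C)O2)[C@H](C)C[C@H]1COCc3ccccc3 | intermediate (not isolated)
13 | (2S,3S,6R,7R,9S)-9-(benzyloxymethyl)-3,7-dimethyl-2-(triisopropylsilyloxymethyl)oxonane-3,6-diol | O1[C@@H](CO[Si](C(C)C)(C(C)C)C(C)C)[C@@](C)(O)CC[C@@H](O)[C@H](C)C[C@H]1COCc2ccccc2 | intermediate
14 | (2S,3S,6R,7R,9S)-9-(benzyloxymethyl)-6-methoxy-3,7-dimethyl-2-(triisopropylsilyloxymethyl)oxonan-3-ol | O1[C@@H](CO[Si](C(C)C)(C(C)C)C(C)C)[C@@](C)(O)CC[C@@H](OC)[C@H](C)C[C@H]1COCc2ccccc2 | intermediate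
15 | (2S,3S,6R,7R,9S)-9-(hydroxymethyl)-6-methoxy-3,7-dimethyl-2-(triisopropylsilyloxymethyl)oxonan-3-ol | O1[C@@H](CO[Si](C(C)C)(C(C)C)C(C)C)[C@@](C)(O)CC[C@@H](OC)[C@H](C)C[C@H]1CO | intermediate
16 | C10 aldehyde (formyl on C9 of the oxonane of 15) | O1[C@@H](CO[Si](C(C)C)(C(C)C)C(C)C)[C@@](C)(O)CC[C@@H](OC)[C@H](C)C[C@H]1C=O | intermediate (not isolated)
17 | (E)-4-[(2S,3S,6R,7R,9S)-3-hydroxy-6-methoxy-3,7-dimethyl-2-(triisopropylsilyloxymethyl)oxonan-9-yl]but-3-en-2-one | O1[C@@H](CO[Si](C(C)C)(C(C)C)C(C)C)[C@@](C)(O)CC[C@@H](OC)[C@H](C)C[C@H]1/C=C/C(C)=O | intermediate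
18 | (2S,3S,6R,7R,9S)-6-methoxy-3,7-dimethyl-9-[(E)-3-methylbuta-1,3-dienyl]-2-(triisopropylsilyloxymethyl)oxonan-3-ol | O1[C@@H](CO[Si](C(C)C)(C(C)C)C(C)C)[C@@](C)(O)CC[C@@H](OC)[C@H](C)C[C@H]1/C=C/C(C)=C | intermediate
19 | (2S,3S,6R,7R,9S)-2-(hydroxymethyl)-6-methoxy-3,7-dimethyl-9-[(E)-3-methylbuta-1,3-dienyl]oxonan-3-ol | O1[C@@H](CO)[C@@](C)(O)CC[C@@H](OC)[C@H](C)C[C@H]1/C=C/C(C)=C | intermediate
20 | C1 aldehyde (formyl on C2 of the oxonane of 19) | O1[C@@H](C=O)[C@@](C)(O)CC[C@@H](OC)[C@H](C)C[C@H]1/C=C/C(C)=C | intermediate (not isolated)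
21 | enone tetraene (C2 bears (E)-3-oxobut-1-enyl; C9 bears (E)-3-methylbuta-1,3-dienyl) | O1[C@@H](/C=C/C(C)=O)[C@@](C)(O)CC[C@@H](OC)[C@H](C)C[C@H]1/C=C/C(C)=C | intermediate (not isolated)
22 | tricyclic methyl ketone (cycloadduct; C11=C12; acetyl on C14) | O1[C@@H]2[C@@](C)(O)CC[C@@H](OC)[C@H](C)C[C@H]1[C@@H]3C=C(C)C[C@@H](C(C)=O)[C@H]23 | intermediate
23 | tricyclic isopropenyl compound | O1[C@@H]2[C@@](C)(O)CC[C@@H](OC)[C@H](C)C[C@H]1[C@@H]3C=C(C)C[C@@H](C(C)=C)[C@H]23 | intermediate
24 | B-alkyl-9-BBN adduct at C16 | O1[C@@H]2[C@@](C)(O)CC[C@@H](OC)[C@H](C)C[C@H]1[C@@H]3C=C(C)C[C@@H]([C@@H](C)CB4C5CCCC4CCC5)[C@H]23 | intermediate (not isolated)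
25 | tricyclic primary alcohol (15R; C16–OH) | O1[C@@H]2[C@@](C)(O)CC[C@@H](OC)[C@H](C)C[C@H]1[C@@H]3C=C(C)C[C@@H]([C@@H](C)CO)[C@H]23 | intermediate
26 | primary triflate of 25 | O1[C@@H]2[C@@](C)(O)CC[C@@H](OC)[C@H](C)C[C@H]1[C@@H]3C=C(C)C[C@@H]([C@@H](C)COS(=O)(=O)C(F)(F)F)[C@H]23 | intermediate (not isolated)
27 | tetracyclic alkene (11,12-didehydro, 11-deacetoxy target) | CO[C@@H]1CC[C@]2(C)OC[C@H](C)[C@@H]3CC(C)=C[C@@H]4[C@H]3[C@@H]2O[C@H]4C[C@H]1C | intermediate
28 | C11 alkylborane (11β-BH2, 12α-CH3) | CO[C@@H]1CC[C@]2(C)OC[C@H](C)[C@@H]3C[C@@H](C)[C@H](B)[C@@H]4[C@H]3[C@@H]2O[C@H]4C[C@H]1C | intermediate (not isolated)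
29 | tetracyclic 11β-alcohol (11-epi deacetyl target) | CO[C@@H]1CC[C@]2(C)OC[C@H](C)[C@@H]3C[C@@H](C)[C@H](O)[C@@H]4[C@H]3[C@@H]2O[C@H]4C[C@H]1C | intermediate
30 | tetracyclic C11 ketone | CO[C@@H]1CC[C@]2(C)OC[C@H](C)[C@@H]3C[C@@H](C)C(=O)[C@@H]4[C@H]3[C@@H]2O[C@H]4C[C@H]1C | intermediate
31 | tetracyclic 11α-alcohol (deacetyl target) | CO[C@@H]1CC[C@]2(C)OC[C@H](C)[C@@H]3C[C@@H](C)[C@@H](O)[C@@H]4[C@H]3[C@@H]2O[C@H]4C[C@H]1C | intermediate
32 | CNP0289153.2 | CO[C@@H]1CC[C@]2(C)OC[C@H](C)[C@@H]3C[C@@H](C)[C@@H](OC(C)=O)[C@@H]4[C@H]3[C@@H]2O[C@H]4C[C@H]1C | target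

**Step count**

Total: 22 steps. Longest linear sequence: 22 steps (1 → 32); the route is linear.

**Steps most likely to fail, and fallbacks**

Step 9 (the step marked as a proposed new method). The silyl hydride may fail to reach the ring alkene, so that intermolecular hydrosilylation, alkene migration or delivery of silicon to C7 takes over. The fallback uses known chemistry, sets out from 10 and returns at 13. Hydroxyl-directed epoxidation with VO(acac)2 and t-BuOOH, in which the vanadate ester of the C3 hydroxyl delivers oxygen to the face the tether would have used, should give the cis-6,7-epoxide F1. Diethylaluminium 2,2,6,6-tetramethylpiperidide should isomerise it to the exocyclic-methylene allylic alcohol F2. Hydroxyl-directed hydrogenation with [Ir(cod)(PCy3)(py)]PF6 and H2 then adds hydrogen to C7 from the side of the C6 and C3 hydroxyls, which gives the trans 6-hydroxy-7-methyl arrangement of diol 13.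

Step 15. The β-hydroxy-α-alkoxy aldehyde 20 may fragment by retro-aldol cleavage or epimerise at C2 before it is trapped, and cycloaddition running alongside a slow Wittig reaction may erode facial control. The fallback sets out from 19 and returns at 22. Oxidation with SO3·pyridine, DMSO and i-Pr2NEt is followed at once by a Horner–Wadsworth–Emmons reaction with diethyl (N-methoxy-N-methylcarbamoylmethyl)phosphonate (LiCl, i-Pr2NEt, MeCN). This should give the isolable (E)-N-methoxy-N-methyl enamide tetraene F3, a less reactive dienophile that can be purified. It is then cyclised as a separate thermal operation (toluene, 110 °C) to the amide cycloadduct F4, and MeMgBr converts this Weinreb amide into methyl ketone 22.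

Step 8. With a free tertiary hydroxyl next to the ether oxygen, oligomerisation may outrun closure of the nine-membered ring, through loss of conformational bias or chelation of the ruthenium carbene. The fallback sets out from 9 and returns at 10. The C3 hydroxyl is capped with Et3SiOTf and 2,6-lutidine to give the triethylsilyl ether diene F5, which restores a bulky C3–O substituent gauche to the C2–O bond. Ring-closing metathesis with the same catalyst should then give the oxonene triethylsilyl ether F6. HF·pyridine in THF/pyridine removes the tertiary triethylsilyl group in the presence of the primary triisopropylsilyl ether and gives 10.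

**Further compounds**

F1 | step 9 | cis-6,7-epoxide of 10 on the face of the C3 hydroxyl | O1[C@@H](CO[Si](C(C)C)(C(C)C)C(C)C)[C@@](C)(O)CC[C@H]2O[C@@]2(C)C[C@H]1COCc3ccccc3
F2 | step 9 | (2S,3S,6R,9S)-9-(benzyloxymethyl)-3-methyl-7-methylidene-2-(triisopropylsilyloxymethyl)oxonane-3,6-diol | O1[C@@H](CO[Si](C(C)C)(C(C)C)C(C)C)[C@@](C)(O)CC[C@@H](O)C(=C)C[C@H]1COCc2ccccc2
F3 | step 15 | (E)-N-methoxy-N-methyl enamide tetraene (C2 bears (E)-CH=CH–C(O)N(OMe)Me; C9 bears the diene) | O1[C@@H](/C=C/C(=O)N(C)OC)[C@@](C)(O)CC[C@@H](OC)[C@H](C)C[C@H]1/C=C/C(C)=C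
F4 | step 15 | tricyclic Weinreb amide cycloadduct (C(O)N(OMe)Me on C14) | O1[C@@H]2[C@@](C)(O)CC[C@@H](OC)[C@H](C)C[C@H]1[C@@H]3C=C(C)C[C@@H](C(=O)N(C)OC)[C@H]23
F5 | step 8 | C3 triethylsilyl ether of diene 9 | C=C(C)C[C@@H](COCc1ccccc1)O[C@@H](CO[Si](C(C)C)(C(C)C)C(C)C)[C@@](C)(O[Si](CC)(CC)CC)CCC=C
F6 | step 8 | C3 triethylsilyl ether of oxonene 10 | O1[C@@H](CO[Si](C(C)C)(C(C)C)C(C)C)[C@@](C)(O[Si](CC)(CC)CC)CC/C=C(C)\C[C@H]1COCc2ccccc2
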